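**Retrosynthetic overview** (germacrane numbering: ring C1–C10 with C2 = ketone, C4 bearing C15H2OAc, ring-trans C4=C5, C6–O, C7, C8–OAc, C10 bearing exo-methylene C14; lactone ring O–C6–C7–C11(=C13H2)–C12(=O))
1. The target comes from its 8α-alcohol by acetylation. The alcohol is disconnected at C7–C8: an intramolecular Cr(II)-mediated (Nozaki–Hiyama–Kishi) γ-allylation of a C8 aldehyde by a 3-(bromomethyl)butenolide.
2. Enabling feature: the array C13=C11–C7–C8–O is a homoallylic alcohol whose carbon C7 is the β-carbon of the α-methylene-γ-lactone ring. The lactone can therefore exist as a butenolide before the carbocycle is closed, and one C–C bond formation closes the ten-membered ring, sets C7 and C8 and unveils the exo-methylene lactone.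
3. The butenolide (first ring) comes from ring-closing metathesis of the 2-(bromomethyl)acrylate of a C6 vinyl carbinol. The trisubstituted C4=C5 alkene comes from Red-Al trans-hydroalumination/iodination/hydroxymethylation of a propargylic alcohol. C6 comes from a catalytic asymmetric alkynylation of acrolein.
4. The chain is assembled on (S)-epichlorohydrin as a C1–C2–C3 linchpin between a vinyl Grignard (C8–C10, C14) and acetylide (C4–C5). C2 is carried as a carbinol (temporary stereocentre) and oxidised late.
5. Ring order: γ-lactone (step 11) first, ten-membered carbocycle (step 14) last.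

Key step: step 14

Assumption: the (R,R)-ProPhenol–zinc catalyst is taken to deliver the alkynyl group to the Re face of acrolein (6S carbinol); should the sense prove opposite, the (S,S)-ligand is used.

**Step 1**
Reactants: 1 3-bromobut-3-en-1-ol
Product: 2 [(3-bromobut-3-en-1-yl)oxy](tert-butyl)dimethylsilane
Conditions: TBSCl, imidazole, DMF, 0 °C → rt
Reagents that add atoms: tert-butyldimethylsilyl chloride, C[Si](C)(Cl)C(C)(C)C
Why: Standard imidazole-mediated silylation of a primary alcohol; the vinyl bromide is inert.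

**Step 2**
Reactants: 2 silyl ether; 3 (S)-epichlorohydrin
Product: 6 tert-butyldimethyl({3-methylidene-4-[(2S)-oxiran-2-yl]butyl}oxy)silane, via vinyl Grignard reagent 4 (not isolated), via chlorohydrin 5 (not isolated)
Conditions: Mg, THF, 40 °C; CuI (10 mol %), 3, −40 → 0 °C; then 2 M NaOH aq., rt
Reagents that add atoms: none
Why: Copper-catalysed Grignard opening of the epoxide terminus of epichlorohydrin followed by base-induced closure of the chlorohydrin (standard epichlorohydrin homologation) forms C10–C1 and carries the chiral-pool C2 centre over untouched (its C–O bond is never broken); this centre is temporary and ends as the ketone.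

**Step 3**
Reactants: 6 epoxide; 7 lithium acetylide–ethylenediamine complex
Product: 8 (4S)-8-[(tert-butyldimethylsilyl)oxy]-6-methylideneoct-1-yn-4-ol
Conditions: 7 (3 equiv), DMSO, 0 °C → rt; H2O
Reagents that add atoms: none
Why: SN2 opening of the terminal epoxide at its CH2 (C3) by acetylide forms C3–C4 and leaves C2 unchanged.

**Step 4**
Reactants: 8 homopropargylic alcohol
Product: 9 (4S)-4,8-bis[(tert-butyldimethylsilyl)oxy]-6-methylideneoct-1-yne
Conditions: TBSCl, imidazole, DMAP (cat.), DMF, rt
Reagents that add atoms: tert-butyldimethylsilyl chloride, C[Si](C)(Cl)C(C)(C)C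
Why: Standard silylation of the secondary C2 alcohol; the terminal alkyne C–H is not affected.

**Step 5**
Reactants: 9 alkyne; 10 acrolein
Product: 12 (3S,7S)-7,11-bis[(tert-butyldimethylsilyl)oxy]-9-methylideneundec-1-en-4-yn-3-ol, via alkynyl(methyl)zinc 11 (not isolated)
Conditions: (R,R)-ProPhenol (20 mol %), Ph3PO (40 mol %), Me2Zn (3 equiv), toluene, 0 °C; then 10 (slow addition), 0–4 °C; NH4Cl aq.
Reagents that add atoms: none
Why: Zn–ProPhenol-catalysed enantioselective 1,2-alkynylation of an α,β-unsaturated aldehyde; the dinuclear zinc catalyst controls Re-face delivery and sets C6 (S here; the same centre is R in the lactone after the change in CIP priorities).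

**Step 6**
Reactants: 12 enynol
Product: 14 (3S,4Z,7S)-7,11-bis[(tert-butyldimethylsilyl)oxy]-5-iodo-9-methylideneundeca-1,4-dien-3-ol, via cyclic vinylalanate 13 (not isolated)
Conditions: Red-Al, THF, 0 °C → rt; EtOAc; then I2, THF, −78 → 0 °C
Reagents that add atoms: iodine, II
Why: Alkoxide-directed trans-hydroalumination of the propargylic alcohol places Al on the distal carbon C4 syn to C6 (five-membered alanate), and iodinolysis with retention gives the Z-iodide, which fixes C3 trans to C6 across the future ring alkene; the vinyl and 1,1-disubstituted alkenes are inert.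

**Step 7**
Reactants: 14 vinyl iodide
Product: 16 (2Z,4S)-2-{(2S)-2,6-bis[(tert-butyldimethylsilyl)oxy]-4-methylidenehexyl}hexa-2,5-diene-1,4-diol, via dilithio vinyllithium alkoxide 15 (not isolated)
Conditions: t-BuLi (3.1 equiv), Et2O, −78 °C; then CH2O (monomeric, from cracked paraformaldehyde, THF), −78 → −40 °C; H2O
Reagents that add atoms: formaldehyde, C=O
Why: Iodine–lithium exchange proceeds with retention of alkene geometry and the vinyllithium is hydroxymethylated by formaldehyde, which installs C15 cis to C6; −78 °C in ether should suppress 1,4-silyl migration from the C2 silyl ether and carbolithiation of the pendant alkenes.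

**Step 8**
Reactants: 16 diol
Product: 17 (2Z,4S)-2-{(2S)-2,6-bis[(tert-butyldimethylsilyl)oxy]-4-methylidenehexyl}-4-hydroxyhexa-2,5-dien-1-yl acetate
Conditions: AcCl (1.05 equiv), 2,4,6-collidine, CH2Cl2, −78 °C
Reagents that add atoms: acetyl chloride, CC(=O)Cl
Why: Kinetically selective acylation of the primary allylic C15 hydroxyl over the hindered secondary bis-allylic C6 hydroxyl under non-acidic conditions.

**Step 9**
Reactants: 18 2-(bromomethyl)acrylic acid
Product: 19 2-(bromomethyl)acryloyl chloride
Conditions: (COCl)2, DMF (cat.), CH2Cl2, 0 °C → rt; used crude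
Reagents that add atoms: oxalyl chloride, ClC(=O)C(=O)Cl
Why: Standard acid chloride formation through the Vilsmeier-type intermediate; the allylic bromide is untouched.

**Step 10**
Reactants: 17 monoacetate; 19 acid chloride
Product: 20 (3S,4Z)-6-acetoxy-5-{(2S)-2,6-bis[(tert-butyldimethylsilyl)oxy]-4-methylidenehexyl}hexa-1,4-dien-3-yl 2-(bromomethyl)prop-2-enoate
Conditions: 19 (1.5 equiv), 2,6-lutidine, CH2Cl2, −20 → 0 °C
Reagents that add atoms: none
Why: O-acylation of the C6 alcohol by an acid chloride with retention at C6; the hindered, weakly nucleophilic base avoids SN2′ attack on the bromomethylacrylate.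

**Step 11**
Reactants: 20 acrylate ester
Product: 21 (2Z)-2-{(2S)-2,6-bis[(tert-butyldimethylsilyl)oxy]-4-methylidenehexyl}-3-[(2R)-4-(bromomethyl)-5-oxo-2,5-dihydrofuran-2-yl]prop-2-en-1-yl acetate
Conditions: Grubbs II (10 mol %), CH2Cl2 (5 mM), 40 °C
Reagents that add atoms: none
Why: Ring-closing metathesis of an allylic acrylate to a butenolide closes the lactone ring, initiating at the monosubstituted C6 vinyl group and closing onto the 1,1-disubstituted acrylate with loss of ethylene; the trisubstituted and remote 1,1-disubstituted alkenes should not compete and C6 is not touched.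

**Step 12**
Reactants: 21 bis-silyl ether
Product: 22 (2Z)-3-[(2R)-4-(bromomethyl)-5-oxo-2,5-dihydrofuran-2-yl]-2-[(2S)-2,6-dihydroxy-4-methylidenehexyl]prop-2-en-1-yl acetate
Conditions: HF (48 % aq.), MeCN, 0 °C → rt
Reagents that add atoms: none
Why: Acidic fluoride cleaves both silyl ethers; no nucleophilic amine or base is present, so the allylic bromide, the acetate and the base-labile C6–H of the butenolide should survive.

**Step 13**
Reactants: 22 diol
Product: 23 (2Z)-3-[(2R)-4-(bromomethyl)-5-oxo-2,5-dihydrofuran-2-yl]-2-(4-methylidene-2,6-dioxohexyl)prop-2-en-1-yl acetate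
Conditions: Dess–Martin periodinane (3 equiv), NaHCO3, CH2Cl2, 0 °C → rt; crude used at once
Reagents that add atoms: none
Why: Buffered Dess–Martin oxidation converts the primary alcohol into the β,γ-unsaturated C8 aldehyde and the C2 carbinol into the skipped dienone (erasing the temporary stereocentre) under non-enolising conditions that should not move the double bonds.

**Step 14**
Reactants: 23 keto aldehyde
Product: 25 [(3aR,4S,10Z,11aR)-4-hydroxy-3,6-dimethylidene-2,8-dioxo-2,3,3a,4,5,6,7,8,9,11a-decahydrocyclodeca[b]furan-10-yl]methyl acetate, via allylchromium(III) species 24 (not isolated)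
Conditions: CrCl2 (10 equiv), degassed THF, rt, syringe-pump addition of 23 (final 2 mM); pH 7 buffer work-up
Reagents that add atoms: none
Why: Two equivalents of CrCl2 reduce the allylic C13–Br bond to the allylchromium(III) species 24, which adds through its γ-carbon C7 (SE2′) to the tethered C8 aldehyde in a closed six-membered chair transition state; the closest precedents are the Nozaki–Hiyama–Kishi γ-allylation of aldehydes by 3-(bromomethyl)furan-2(5H)-ones and chromium-mediated allylations used to close ten-membered germacrane rings. The ten-membered carbocycle is closed in a 10-exo-trig mode at the aldehyde carbon, while the pre-formed lactone ring is kept and its endocyclic C7=C11 bond shifts to the exocyclic C11=C13 methylene. C7 is controlled by the C6 stereocentre: the aldehyde adds to the butenolide face anti to the C6–C5 bond, which gives the trans-fused lactone. C8 is controlled by the chair transition state, in which the aldehyde chain (C9) is pseudo-equatorial and the ring-locked E γ-substituent (C6) enforces the anti (crotyl-type) relationship, i.e. the 8α-hydroxyl. The step needs chemoselectivity for the aldehyde over the C2 ketone and the esters (intrinsic to organochromium reagents; attack on C2 would also need a six-membered ring containing the E-C4=C5 bond) and cyclisation over oligomerisation (high dilution, slow addition). It also needs no reductive 1,4-loss of the lactone carboxylate; the C6–O bond lies in the nodal plane of the allyl π-system.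

**Step 15**
Reactants: 25 hydroxy macrocycle
Product: 26 [(3aR,4S,10Z,11aR)-4-acetoxy-3,6-dimethylidene-2,8-dioxo-2,3,3a,4,5,6,7,8,9,11a-decahydrocyclodeca[b]furan-10-yl]methyl acetate (CNP0183179.1)
Conditions: Ac2O, pyridine, DMAP (cat.), CH2Cl2, 0 °C
Reagents that add atoms: acetic anhydride, CC(=O)OC(C)=O
Why: Standard acetylation of the secondary C8 alcohol under mild conditions that leave all stereocentres and the skipped dienone untouched.

**Compound list**
1 | 3-bromobut-3-en-1-ol | C=C(Br)CCO | starting material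
2 | [(3-bromobut-3-en-1-yl)oxy](tert-butyl)dimethylsilane | CC(C)(C)[Si](C)(C)OCCC(Br)=C | intermediate
3 | (S)-epichlorohydrin, (2S)-2-(chloromethyl)oxirane | ClC[C@@H]1CO1 | starting material
4 | {4-[(tert-butyldimethylsilyl)oxy]but-1-en-2-yl}magnesium bromide (formed in situ) | CC(C)(C)[Si](C)(C)OCCC(=C)[Mg]Br | intermediate
5 | (2S)-6-[(tert-butyldimethylsilyl)oxy]-1-chloro-4-methylidenehexan-2-ol (formed in situ) | CC(C)(C)[Si](C)(C)OCCC(=C)C[C@H](O)CCl | intermediate
6 | tert-butyldimethyl({3-methylidene-4-[(2S)-oxiran-2-yl]butyl}oxy)silane | CC(C)(C)[Si](C)(C)OCCC(=C)C[C@H]1CO1 | intermediate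
7 | lithium acetylide–ethylenediamine complex | [Li+].[C-]#C.NCCN | starting material
8 | (4S)-8-[(tert-butyldimethylsilyl)oxy]-6-methylideneoct-1-yn-4-ol | CC(C)(C)[Si](C)(C)OCCC(=C)C[C@H](O)CC#C | intermediate
9 | (4S)-4,8-bis[(tert-butyldimethylsilyl)oxy]-6-methylideneoct-1-yne | CC(C)(C)[Si](C)(C)OCCC(=C)C[C@H](O[Si](C)(C)C(C)(C)C)CC#C | intermediate
10 | acrolein (prop-2-enal) | C=CC=O | starting material
11 | methylzinc acetylide of 9 (formed in situ) | CC(C)(C)[Si](C)(C)OCCC(=C)C[C@H](O[Si](C)(C)C(C)(C)C)CC#C[Zn]C | intermediate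
12 | (3S,7S)-7,11-bis[(tert-butyldimethylsilyl)oxy]-9-methylideneundec-1-en-4-yn-3-ol | CC(C)(C)[Si](C)(C)OCCC(=C)C[C@H](O[Si](C)(C)C(C)(C)C)CC#C[C@@H](O)C=C | intermediate
13 | sodium bis(2-methoxyethoxy) 1,2-oxaaluminate (five-membered ring Al–O–C6–C5=C4) from 12 (formed in situ) | [Na+].CC(C)(C)[Si](C)(C)OCCC(=C)C[C@H](O[Si](C)(C)C(C)(C)C)CC1=C[C@H](C=C)O[Al-]1(OCCOC)OCCOC | intermediate
14 | (3S,4Z,7S)-7,11-bis[(tert-butyldimethylsilyl)oxy]-5-iodo-9-methylideneundeca-1,4-dien-3-ol | CC(C)(C)[Si](C)(C)OCCC(=C)C[C@H](O[Si](C)(C)C(C)(C)C)C/C(I)=C/[C@@H](O)C=C | intermediate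
15 | dilithio derivative of 14 (C4–Li, C6–OLi; formed in situ) | CC(C)(C)[Si](C)(C)OCCC(=C)C[C@H](O[Si](C)(C)C(C)(C)C)C/C([Li])=C/[C@@H](O[Li])C=C | intermediate
16 | (2Z,4S)-2-{(2S)-2,6-bis[(tert-butyldimethylsilyl)oxy]-4-methylidenehexyl}hexa-2,5-diene-1,4-diol | CC(C)(C)[Si](C)(C)OCCC(=C)C[C@H](O[Si](C)(C)C(C)(C)C)C/C(CO)=C/[C@@H](O)C=C | intermediate
17 | (2Z,4S)-2-{(2S)-2,6-bis[(tert-butyldimethylsilyl)oxy]-4-methylidenehexyl}-4-hydroxyhexa-2,5-dien-1-yl acetate | CC(C)(C)[Si](C)(C)OCCC(=C)C[C@H](O[Si](C)(C)C(C)(C)C)C/C(COC(C)=O)=C/[C@@H](O)C=C | intermediate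
18 | 2-(bromomethyl)acrylic acid | C=C(CBr)C(=O)O | starting material
19 | 2-(bromomethyl)acryloyl chloride | C=C(CBr)C(=O)Cl | intermediate
20 | (3S,4Z)-6-acetoxy-5-{(2S)-2,6-bis[(tert-butyldimethylsilyl)oxy]-4-methylidenehexyl}hexa-1,4-dien-3-yl 2-(bromomethyl)prop-2-enoate | CC(C)(C)[Si](C)(C)OCCC(=C)C[C@H](O[Si](C)(C)C(C)(C)C)C/C(COC(C)=O)=C/[C@@H](OC(=O)C(=C)CBr)C=C | intermediate
21 | (2Z)-2-{(2S)-2,6-bis[(tert-butyldimethylsilyl)oxy]-4-methylidenehexyl}-3-[(2R)-4-(bromomethyl)-5-oxo-2,5-dihydrofuran-2-yl]prop-2-en-1-yl acetate | CC(C)(C)[Si](C)(C)OCCC(=C)C[C@H](O[Si](C)(C)C(C)(C)C)C/C(COC(C)=O)=C/[C@H]1OC(=O)C(CBr)=C1 | intermediate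
22 | (2Z)-3-[(2R)-4-(bromomethyl)-5-oxo-2,5-dihydrofuran-2-yl]-2-[(2S)-2,6-dihydroxy-4-methylidenehexyl]prop-2-en-1-yl acetate | OCCC(=C)C[C@H](O)C/C(COC(C)=O)=C/[C@H]1OC(=O)C(CBr)=C1 | intermediate
23 | (2Z)-3-[(2R)-4-(bromomethyl)-5-oxo-2,5-dihydrofuran-2-yl]-2-(4-methylidene-2,6-dioxohexyl)prop-2-en-1-yl acetate | O=CCC(=C)CC(=O)C/C(COC(C)=O)=C/[C@H]1OC(=O)C(CBr)=C1 | intermediate
24 | allylchromium(III) dichloride derived from 23 (Cr on C13; formed in situ) | O=CCC(=C)CC(=O)C/C(COC(C)=O)=C/[C@H]1OC(=O)C(C[Cr](Cl)Cl)=C1 | intermediate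
25 | [(3aR,4S,10Z,11aR)-4-hydroxy-3,6-dimethylidene-2,8-dioxo-2,3,3a,4,5,6,7,8,9,11a-decahydrocyclodeca[b]furan-10-yl]methyl acetate (8α-hydroxy, trans-fused lactone) | C=C1CC(=O)C/C(COC(C)=O)=C/[C@H]2OC(=O)C(=C)[C@@H]2[C@@H](O)C1 | intermediate
26 | [(3aR,4S,10Z,11aR)-4-acetoxy-3,6-dimethylidene-2,8-dioxo-2,3,3a,4,5,6,7,8,9,11a-decahydrocyclodeca[b]furan-10-yl]methyl acetate (8α,15-diacetoxy-2-oxogermacra-4,10(14),11(13)-trien-12,6α-olide) | C=C1CC(=O)C/C(COC(C)=O)=C/[C@H]2OC(=O)C(=C)[C@@H]2[C@@H](OC(C)=O)C1 | target

**Totals**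
Total step count: 15. Longest linear sequence: 14 steps (steps 1–8 and 10–15; step 9 is a one-step side branch).

**Steps most likely to fail**

1. Step 14 (key macrocyclisation). The aldehyde may be attacked on the wrong face in the macrocyclic transition state, which would give the C8 epimer; at insufficient dilution intermolecular coupling would compete. Fallback: setting out from 23, the same chromium-mediated closure is accepted with the opposite aldehyde face, giving the 8-epimeric (8β-hydroxy) macrocyclic alcohol F1. A Mitsunobu esterification (AcOH, PPh3, DIAD, toluene, 0 °C) then installs the acetate with inversion at C8 and comes back to the route directly at 26, so that C8 is set by substitution and no longer by the transition state.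

2. Step 13 (double oxidation to the skipped keto aldehyde). The β,γ-double bonds may migrate into conjugation, or the 1,5-keto aldehyde may undergo intramolecular aldol reaction during oxidation and handling; the free 2-ketone could later also engage the 8-hydroxyl transannularly. Fallback: setting out from 21, only the primary silyl ether is cleaved (48 % aq. HF, MeCN, −20 °C, monitored) to give the C8 alcohol that keeps the C2 silyl ether F2. Buffered Dess–Martin oxidation gives the mono-aldehyde F3, which is cyclised with CrCl2 as in step 14 to the C2-silyloxy macrocyclic alcohol F4. Acetylation (Ac2O, pyridine) gives the C2-silyloxy 8-acetate F5, acidic fluoride (aq. HF, MeCN, rt) frees the C2 alcohol F6, and a final buffered Dess–Martin oxidation unveils the ketone only at the very end, coming back to the route at 26.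

3. Step 5 (asymmetric alkynylation of acrolein). Enantiofacial discrimination may be insufficient with the small, reactive acrolein, and polymerisation or methyl transfer may compete. Fallback: setting out from 9, deprotonation (n-BuLi, THF, −78 °C) and addition to acrolein should give 12 together with its C6 epimer, the (3R,7S)-enynol F7, in roughly equal amounts. A lipase-catalysed kinetic resolution (Amano PS or AK lipase, vinyl acetate, MTBE, rt) is expected, by the usual size rule for secondary alcohols, to acylate the 6R epimer to its acetate F8 and leave 12, which is separated by chromatography and comes back to the route at 12.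

**Further compounds**
F1 | step 14 | 8-epimer of 25, [(3aR,4R,10Z,11aR)-4-hydroxy-3,6-dimethylidene-2,8-dioxo-2,3,3a,4,5,6,7,8,9,11a-decahydrocyclodeca[b]furan-10-yl]methyl acetate | C=C1CC(=O)C/C(COC(C)=O)=C/[C@H]2OC(=O)C(=C)[C@@H]2[C@H](O)C1
F2 | step 13 | (2Z)-3-[(2R)-4-(bromomethyl)-5-oxo-2,5-dihydrofuran-2-yl]-2-{(2S)-2-[(tert-butyldimethylsilyl)oxy]-6-hydroxy-4-methylidenehexyl}prop-2-en-1-yl acetate | OCCC(=C)C[C@H](O[Si](C)(C)C(C)(C)C)C/C(COC(C)=O)=C/[C@H]1OC(=O)C(CBr)=C1
F3 | step 13 | (2Z)-3-[(2R)-4-(bromomethyl)-5-oxo-2,5-dihydrofuran-2-yl]-2-{(2S)-2-[(tert-butyldimethylsilyl)oxy]-4-methylidene-6-oxohexyl}prop-2-en-1-yl acetate | O=CCC(=C)C[C@H](O[Si](C)(C)C(C)(C)C)C/C(COC(C)=O)=C/[C@H]1OC(=O)C(CBr)=C1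
F4 | step 13 | analogue of 25 with (2S)-OTBS at C2 in place of the ketone (8α-hydroxy, trans-fused lactone) | C=C1C[C@H](O[Si](C)(C)C(C)(C)C)C/C(COC(C)=O)=C/[C@H]2OC(=O)C(=C)[C@@H]2[C@@H](O)C1
F5 | step 13 | 8-acetate of F4 (analogue of 26 with (2S)-OTBS at C2) | C=C1C[C@H](O[Si](C)(C)C(C)(C)C)C/C(COC(C)=O)=C/[C@H]2OC(=O)C(=C)[C@@H]2[C@@H](OC(C)=O)C1
F6 | step 13 | (2S)-2-hydroxy analogue of 26 (C2 carbinol in place of the ketone) | C=C1C[C@H](O)C/C(COC(C)=O)=C/[C@H]2OC(=O)C(=C)[C@@H]2[C@@H](OC(C)=O)C1
F7 | step 5 | C6 epimer of 12, (3R,7S)-7,11-bis[(tert-butyldimethylsilyl)oxy]-9-methylideneundec-1-en-4-yn-3-ol | CC(C)(C)[Si](C)(C)OCCC(=C)C[C@H](O[Si](C)(C)C(C)(C)C)CC#C[C@H](O)C=C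
F8 | step 5 | acetate of F7, (3R,7S)-7,11-bis[(tert-butyldimethylsilyl)oxy]-9-methylideneundec-1-en-4-yn-3-yl acetate | CC(C)(C)[Si](C)(C)OCCC(=C)C[C@H](O[Si](C)(C)C(C)(C)C)CC#C[C@H](OC(C)=O)C=C
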